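**Plan**

- Ring A is numbered C1 (OMe), C2 (Br), C3 (H), C4 (OH), C5 (O-aryl), C6 (Br). C1–OMe lies para to C4–OH, so ring A is a hydroquinone monomethyl ether, the pattern an alkoxycarbene benzannulation delivers.
- Retrosynthesis first removes C6–Br (electrophilic bromination) and C2–Br (ipso-substitution of a C2–SiMe3 group), then cuts ring A at C1–C6, C5–C4 and C4–C3.
- The pieces are a methoxy(α-silylvinyl)carbene chromium complex (C1–C2–C3 with the OMe), one CO ligand (C4 with its OH) and 2,4-dibromophenyl ethynyl ether (C5–C6, already carrying ring B and the diaryl ether oxygen).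
- Forward: the carbene complex comes from (1-bromovinyl)trimethylsilane and Cr(CO)6; the ynol ether comes from 2,4-dibromophenol by vinylation, bromination and two dehydrobrominations. Ring B is present throughout; ring A arises in the benzannulation, followed by acetylation, double bromination and deacetylation.
- The target has no stereocentre; the only stereochemical element on the way, the geometry of a bromovinyl ether, disappears on elimination to the alkyne.

Key step: step 5

Assumption: the terminal aryl ethynyl ether is taken to be stable enough in cold solution for use within a few hours, as phenoxyacetylene is; η6 bonding of chromium to ring A is written in SMILES as a dot-separated pair.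

**Route**

Step 1
Reactants: 1 (1-bromovinyl)trimethylsilane; 2 chromium hexacarbonyl
Product: 5 pentacarbonyl[methoxy(1-trimethylsilylvinyl)carbene]chromium, via [1-(trimethylsilyl)vinyl]lithium 3 (not isolated), via lithium acylchromate 4 (not isolated)
Conditions: t-BuLi (2.0 equiv), Et2O, −78 °C; Cr(CO)6, −78 °C → rt; then Me3OBF4, H2O/CH2Cl2, 0 °C
Reagents that add atoms: trimethyloxonium tetrafluoroborate, C[O+](C)C.F[B-](F)(F)F
Why: Bromine–lithium exchange gives the α-silylvinyllithium, which adds to a CO ligand of Cr(CO)6, and O-methylation of the resulting acylchromate completes a Fischer carbene synthesis of the kind routinely run with 2-substituted vinyllithiums, giving the zerovalent chromium carbene complex.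

Step 2
Reactants: 6 2,4-dibromophenol; 7 vinyl acetate
Product: 8 2,4-dibromo-1-(vinyloxy)benzene
Conditions: [Ir(cod)Cl]2 (1 mol %), Na2CO3 (0.6 equiv), toluene, 100 °C
Reagents that add atoms: none
Why: Iridium-catalysed transfer vinylation of a phenol with vinyl acetate (addition of the aryloxide to the coordinated vinyl ester, then β-acetoxy elimination) is a general route to aryl vinyl ethers and should leave the aryl bromides untouched.

Step 3
Reactants: 8 2,4-dibromo-1-(vinyloxy)benzene
Product: 10 (Z)-2,4-dibromo-1-[(2-bromovinyl)oxy]benzene, via 2,4-dibromo-1-(1,2-dibromoethoxy)benzene 9 (not isolated)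
Conditions: Br2 (1.0 equiv), CH2Cl2, −40 °C; solvent removed; then PhNEt2, 90 °C
Reagents that add atoms: bromine, BrBr
Why: Bromine adds to the enol ether double bond far faster than it attacks the deactivated ring, and the labile α-bromide of the dibromo ether is then lost with a β-proton on warming with the aniline base (bromination–dehydrobromination of a vinyl ether, the classical way to 2-bromovinyl ethers); the Z isomer is expected to predominate and any E isomer converges on the same alkyne in step 4.

Step 4
Reactants: 10 (Z)-2,4-dibromo-1-[(2-bromovinyl)oxy]benzene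
Product: 11 2,4-dibromo-1-(ethynyloxy)benzene
Conditions: KOtBu (1.5 equiv), THF, −20 °C → rt; kept cold and used at once
Reagents that add atoms: none
Why: anti-E2 dehydrobromination of a Z-2-bromovinyl aryl ether (the hydrogen on the aryloxy carbon is trans to bromine) is the established route to aryloxyacetylenes such as phenoxyacetylene, and tert-butoxide neither exchanges nor metallates the aryl bromides.

Step 5
Reactants: 5 pentacarbonyl[methoxy(1-trimethylsilylvinyl)carbene]chromium; 11 2,4-dibromo-1-(ethynyloxy)benzene
Product: 13 2-(2,4-dibromophenoxy)-4-methoxy-5-(trimethylsilyl)phenol, via arene tricarbonylchromium complex 12 (not isolated)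
Conditions: 11 (1.5 equiv, added slowly), THF (0.05 M), 50 °C, Ar; then air, rt
Reagents that add atoms: none
Why: Proposed new method: thermal loss of one CO from 5 lets the terminal ynol ether insert into the Cr=C bond with its CH carbon bonding to the carbene carbon (C1–C6), CO then inserts at the aryloxy-bearing carbon to give a chromium-bound dienylketene (C5–C4), and 6π-electrocyclisation of the ketene carbon onto the vinyl CH2 terminus (C4–C3) followed by enolisation gives the Cr(CO)3-bound phenol 12, from which air releases 13. The closest known reaction type is the Dötz benzannulation of alkenyl(alkoxy)carbene chromium complexes with terminal alkynes, which gives 4-alkoxyphenols with the alkyne substituent beside the new hydroxyl; an aryl ethynyl ether has not been shown as the alkyne partner. Ring A is closed as a formal [3+2+1] assembly whose ring-forming event is the 6π-electrocyclisation of the dienylketene, and no stereocentre is formed. The step needs the aryloxy carbon to end beside the CO-derived C4 and needs CO insertion to win over a stalled insertion product or a cyclobutenone. The regiochemistry is secured because the alkyne is terminal, so its unsubstituted carbon goes beside the methoxy-bearing C1 and the donor-substituted carbon stays on chromium. The chemoselectivity is favoured because the dibromophenoxy group is a much weaker donor than the amino or alkoxy groups that arrest ynamine-type insertions, and because alkenyl complexes in THF are the class most prone to benzannulation.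

Step 6
Reactants: 13 2-(2,4-dibromophenoxy)-4-methoxy-5-(trimethylsilyl)phenol
Product: 14 2-(2,4-dibromophenoxy)-4-methoxy-5-(trimethylsilyl)phenyl acetate
Conditions: Ac2O, pyridine, 4-(dimethylamino)pyridine (cat.), CH2Cl2, rt
Reagents that add atoms: acetic anhydride, CC(=O)OC(C)=O
Why: Standard O-acetylation of a phenol, which turns the C4 oxygen from the strongest ring-A director into a weak one so that C3, its only free ortho position, is no longer activated toward bromine.

Step 7
Reactants: 14 2-(2,4-dibromophenoxy)-4-methoxy-5-(trimethylsilyl)phenyl acetate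
Product: 16 3,5-dibromo-2-(2,4-dibromophenoxy)-4-methoxyphenyl acetate, via 5-bromo-2-(2,4-dibromophenoxy)-4-methoxyphenyl acetate 15 (not isolated)
Conditions: Br2 (2.2 equiv), CH2Cl2, −20 °C → rt
Reagents that add atoms: bromine, BrBr
Why: ipso-Bromodesilylation at C2 (ortho to OMe, para to O-aryl) should be the fastest electrophilic event, and the second bromine should then enter C6 by electrophilic aromatic bromination, since C6 is the only ring-A position ortho to both ether oxygens, C3 lies meta to both, and ring B is deactivated by its two bromines.

Step 8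
Reactants: 16 3,5-dibromo-2-(2,4-dibromophenoxy)-4-methoxyphenyl acetate
Product: 17 3,5-dibromo-2-(2,4-dibromophenoxy)-4-methoxyphenol
Conditions: HCl (cat.), MeOH, 45 °C
Reagents that add atoms: none
Why: Acid-catalysed transesterification of the aryl acetate with methanol should free the phenol without affecting the aryl bromides, the methyl ether or the diaryl ether.

**Compound list**

1 | (1-bromovinyl)trimethylsilane | C=C(Br)[Si](C)(C)C | starting material
2 | chromium hexacarbonyl, Cr(CO)6 | O=C=[Cr](=C=O)(=C=O)(=C=O)(=C=O)=C=O | starting material
3 | [1-(trimethylsilyl)vinyl]lithium | [Li]C(=C)[Si](C)(C)C | intermediate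
4 | lithium pentacarbonyl[1-oxido-2-(trimethylsilyl)prop-2-enylidene]chromate (lithium acylchromate) | [Li+].[O-]C(C(=C)[Si](C)(C)C)=[Cr](=C=O)(=C=O)(=C=O)(=C=O)=C=O | intermediate
5 | pentacarbonyl[methoxy(1-trimethylsilylvinyl)carbene]chromium (zerovalent chromium) | COC(C(=C)[Si](C)(C)C)=[Cr](=C=O)(=C=O)(=C=O)(=C=O)=C=O | intermediate
6 | 2,4-dibromophenol | Oc1ccc(Br)cc1Br | starting material
7 | vinyl acetate | CC(=O)OC=C | starting material
8 | 2,4-dibromo-1-(vinyloxy)benzene | C=COc1ccc(Br)cc1Br | intermediate
9 | 2,4-dibromo-1-(1,2-dibromoethoxy)benzene (racemic) | BrCC(Br)Oc1ccc(Br)cc1Br | intermediate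
10 | (Z)-2,4-dibromo-1-[(2-bromovinyl)oxy]benzene | Br/C=C\Oc1ccc(Br)cc1Br | intermediate
11 | 2,4-dibromo-1-(ethynyloxy)benzene | C#COc1ccc(Br)cc1Br | intermediate
12 | tricarbonyl[η6-2-(2,4-dibromophenoxy)-4-methoxy-5-(trimethylsilyl)phenol]chromium (ring A bound to chromium) | COc1cc(Oc2ccc(Br)cc2Br)c(O)cc1[Si](C)(C)C.O=C=[Cr](=C=O)=C=O | intermediate
13 | 2-(2,4-dibromophenoxy)-4-methoxy-5-(trimethylsilyl)phenol | COc1cc(Oc2ccc(Br)cc2Br)c(O)cc1[Si](C)(C)C | intermediate
14 | 2-(2,4-dibromophenoxy)-4-methoxy-5-(trimethylsilyl)phenyl acetate | COc1cc(Oc2ccc(Br)cc2Br)c(OC(C)=O)cc1[Si](C)(C)C | intermediate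
15 | 5-bromo-2-(2,4-dibromophenoxy)-4-methoxyphenyl acetate | COc1cc(Oc2ccc(Br)cc2Br)c(OC(C)=O)cc1Br | intermediate
16 | 3,5-dibromo-2-(2,4-dibromophenoxy)-4-methoxyphenyl acetate | COc1c(Br)cc(OC(C)=O)c(Oc2ccc(Br)cc2Br)c1Br | intermediate
17 | 3,5-dibromo-2-(2,4-dibromophenoxy)-4-methoxyphenol (CNP0140065.0) | COc1c(Br)cc(O)c(Oc2ccc(Br)cc2Br)c1Br | target

**Step count**

Total steps: 8. Longest linear sequence: 7 steps (6 → 17, steps 2 to 8); step 1 is the convergent branch.

**Steps most likely to fail**

1. Step 5. After alkyne insertion the chromium vinylcarbene may rest as a donor-stabilised aryloxycarbene that does not take up CO, the dienylketene may close in a four-electron sense to a cyclobutenone, or the ynol ether may oligomerise at the metal before it inserts. The fallback uses known chemistry, sets out from 6 and rejoins the route at 15. Nucleophilic aromatic substitution of 6 on commercial 2-fluoro-4-methoxybenzaldehyde (K2CO3, DMAc, 130 °C) should give 2-(2,4-dibromophenoxy)-4-methoxybenzaldehyde F1. Baeyer–Villiger oxidation with 3-chloroperbenzoic acid in CH2Cl2 should give 2-(2,4-dibromophenoxy)-4-methoxyphenyl formate F2, and methanolysis (HCl cat., MeOH) should give 2-(2,4-dibromophenoxy)-4-methoxyphenol F3. Acetylation (Ac2O, pyridine) should give 2-(2,4-dibromophenoxy)-4-methoxyphenyl acetate F4. One equivalent of Br2 in CH2Cl2 is expected to substitute the position para to the aryloxy group and ortho to the methoxy group, which gives 15; the second equivalent of bromine then carries 15 on to 16 as in step 7.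

2. Step 4. tert-Butoxide may add across the electron-rich triple bond, or the terminal ynol ether may polymerise during concentration. The fallback sets out from 10 and returns at 11, replacing isolation of the free alkyne by capture and release. KN(SiMe3)2 (2.2 equiv, THF, −78 °C) should eliminate HBr and metallate the alkyne to potassium (2,4-dibromophenoxy)ethynide F5. Me3SiCl should trap it as [(2,4-dibromophenoxy)ethynyl]trimethylsilane F6, a silyl-capped ynol ether that can be purified and stored. K2CO3 (cat.) in MeOH at 0 °C, immediately before the benzannulation, should release 11 in solution.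

3. Step 7. Substitution at the doubly flanked C6 may be slow, which would allow bromination of ring B ortho to its ether oxygen, or acidolysis of the acetate by HBr followed by attack at C3. The fallback places both ring-A bromines before the diaryl ether is made; it sets out from 6 and returns at 17. Commercial 2-fluoro-4-hydroxybenzaldehyde is brominated at both positions ortho to its hydroxyl (Br2, 2 equiv, AcOH), through 5-bromo-2-fluoro-4-hydroxybenzaldehyde F7 to 3,5-dibromo-2-fluoro-4-hydroxybenzaldehyde F8. O-Methylation (MeI, K2CO3, DMF) should give 3,5-dibromo-2-fluoro-4-methoxybenzaldehyde F9. Phenol 6 then displaces the fluoride activated by the ortho formyl group (K2CO3, DMF, 90 °C) to give 3,5-dibromo-2-(2,4-dibromophenoxy)-4-methoxybenzaldehyde F10. Baeyer–Villiger oxidation with 3-chloroperbenzoic acid should give 3,5-dibromo-2-(2,4-dibromophenoxy)-4-methoxyphenyl formate F11, and methanolysis (HCl cat., MeOH) should give 17.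

**Further compounds**

F1 | step 5 | 2-(2,4-dibromophenoxy)-4-methoxybenzaldehyde | COc1ccc(C=O)c(Oc2ccc(Br)cc2Br)c1
F2 | step 5 | 2-(2,4-dibromophenoxy)-4-methoxyphenyl formate | COc1ccc(OC=O)c(Oc2ccc(Br)cc2Br)c1
F3 | step 5 | 2-(2,4-dibromophenoxy)-4-methoxyphenol | COc1ccc(O)c(Oc2ccc(Br)cc2Br)c1
F4 | step 5 | 2-(2,4-dibromophenoxy)-4-methoxyphenyl acetate | COc1ccc(OC(C)=O)c(Oc2ccc(Br)cc2Br)c1
F5 | step 4 | potassium (2,4-dibromophenoxy)ethynide | [K+].[C-]#COc1ccc(Br)cc1Br
F6 | step 4 | [(2,4-dibromophenoxy)ethynyl]trimethylsilane | C[Si](C)(C)C#COc1ccc(Br)cc1Br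
F7 | step 7 | 5-bromo-2-fluoro-4-hydroxybenzaldehyde | O=Cc1cc(Br)c(O)cc1F
F8 | step 7 | 3,5-dibromo-2-fluoro-4-hydroxybenzaldehyde | O=Cc1cc(Br)c(O)c(Br)c1F
F9 | step 7 | 3,5-dibromo-2-fluoro-4-methoxybenzaldehyde | COc1c(Br)cc(C=O)c(F)c1Br
F10 | step 7 | 3,5-dibromo-2-(2,4-dibromophenoxy)-4-methoxybenzaldehyde | COc1c(Br)cc(C=O)c(Oc2ccc(Br)cc2Br)c1Br
F11 | step 7 | 3,5-dibromo-2-(2,4-dibromophenoxy)-4-methoxyphenyl formate | COc1c(Br)cc(OC=O)c(Oc2ccc(Br)cc2Br)c1Br
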